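## Retrosynthetic overview

1. Target ⇐ desilylation, per-acetylation and hydride opening of a 9′α,10′α-epoxide ⇐ C12–C12′ bond by SN2 opening of a cis-fused 10β,12-oxetane (half A) with the primary alkyllithium of half B.
2. Both halves ⇐ one bicyclic diol; its C11–C12 bond and C11 stereocentre ⇐ Büchi [2,3]-sigmatropic rearrangement of a 9β-allylic alcohol (1,3-chirality transfer), reached from the enone by 1,2-reduction and suprafacial perrhenate 1,3-transposition.
3. Oxepane ⇐ 7-endo opening of a side-chain (S)-epoxide by C7–OH; C7–O ⇐ Criegee degradation of isopropenyl; quaternary C6 ⇐ two α′-alkylations of (S)-carvone 1, the second with an iodide made from (S)-α-hydroxy-γ-butyrolactone 2 (source of C3).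
4. Ring order: cyclohexene (bought in 1) → side-chain oxirane → oxepane → oxetane (half A, opened in the coupling) and ring oxirane (half B, opened by hydride).

Assumptions: 2 (commercial, made from L-malic acid) is taken as a purchasable chiral-pool compound; locants are O1, C2(Me2), C3, C4, C5, C6(Me), C7 for the oxepane, C6–C11 for the carbocycle (C10 bears a methyl), C12 for the carbon on C11, primes for half B; β is the face of the C6 methyl, α the opposite face.

## Route

Step 1
Reactants: 2 (S)-α-hydroxy-γ-butyrolactone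
Product: 3 (3S)-2-methylpentane-2,3,5-triol
Conditions: MeMgBr (3.5 equiv), THF, 0 °C → rt; aq. NH4Cl
Reagents that add atoms: methylmagnesium bromide, C[Mg]Br
Why: Double Grignard addition to the lactone carbonyl (after deprotonation of the hydroxyl) builds the gem-dimethyl carbinol C2 and frees the primary hydroxyl without touching the purchased stereocentre, the future C3.

Step 2
Reactants: 3 (3S)-2-methylpentane-2,3,5-triol
Product: 4 acetonide alcohol
Conditions: Me2C(OMe)2, pyridinium p-toluenesulfonate (cat.), CH2Cl2, rt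
Reagents that add atoms: 2,2-dimethoxypropane, COC(C)(C)OC
Why: Acetonide formation is thermodynamically selective for the five-membered dioxolane across the vicinal secondary/tertiary diol, leaving the primary hydroxyl free and blocking later tetrahydrofuran formation.

Step 3
Reactants: 4 acetonide alcohol
Product: 5 acetonide iodide
Conditions: I2, PPh3, imidazole, CH2Cl2, 0 °C → rt
Reagents that add atoms: iodine, II
Why: Appel-type iodination converts the primary alcohol into the primary iodide by SN2 displacement of the oxyphosphonium group; no stereocentre is involved.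

Step 4
Reactants: 1 (S)-carvone
Product: 7 6-methylcarvone, via carvone lithium dienolate 6 (not isolated)
Conditions: LiN(iPr)2, THF, −78 °C; MeI, −78 → −20 °C
Reagents that add atoms: iodomethane, CI
Why: Kinetic α′-deprotonation gives the cross-conjugated lithium enolate, which is C-methylated at C6; the C6 epimer ratio is irrelevant because this centre is re-enolised in step 5.

Step 5
Reactants: 7 6-methylcarvone; 5 acetonide iodide
Product: 9 C6-quaternary enone, via lithium dienolate 8 (not isolated)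
Conditions: LiN(iPr)2, THF, −78 °C; then 5, HMPA, −78 → 0 °C
Reagents that add atoms: none
Why: Enolate alkylation (SN2 on the primary iodide) creates the quaternary C6 with the electrophile entering anti to the neighbouring isopropenyl group, so the methyl ends cis and the side chain trans to it (1,2-induction from the carvone stereocentre).

Step 6
Reactants: 9 C6-quaternary enone
Product: 10 side-chain diol
Conditions: AcOH/H2O (4:1), 45 °C
Reagents that add atoms: none
Why: Acid-catalysed ketal hydrolysis releases the secondary/tertiary diol; the enone and the isopropenyl group are inert to aqueous acetic acid.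

Step 7
Reactants: 10 side-chain diol
Product: 13 epoxy enone, via cyclic orthoacetate 11 (not isolated), via chloro acetate 12 (not isolated)
Conditions: MeC(OMe)3, pyridinium p-toluenesulfonate (cat.), CH2Cl2, rt; Me3SiCl, CH2Cl2, 0 °C; K2CO3, MeOH, rt
Reagents that add atoms: none
Why: Kolb–Sharpless one-pot diol-to-epoxide conversion: the cyclic orthoacetate is opened through its acetoxonium ion by chloride at the tertiary carbon and base then closes the oxirane from the secondary alkoxide, so the C3–O bond is never broken and C3 stays (S).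

Step 8
Reactants: 13 epoxy enone
Product: 15 7β-acetoxy enone, via methoxy hydroperoxide 14 (not isolated)
Conditions: O3, CH2Cl2/MeOH (4:1), −78 °C; then Ac2O, Et3N, DMAP (cat.), 0 °C → rt
Reagents that add atoms: ozone, [O-][O+]=O; methanol, CO
Why: Ozone attacks the electron-rich isopropenyl group much faster than the enone, and the α-methoxy hydroperoxide undergoes acylation-triggered Criegee rearrangement in which C7 migrates to oxygen with retention, turning the purchased carvone stereocentre into the C7–O stereocentre.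

Step 9
Reactants: 15 7β-acetoxy enone
Product: 16 7β,11β-diol
Conditions: iBu2AlH (5 equiv), CH2Cl2, −78 °C
Reagents that add atoms: none
Why: iBu2AlH reduces the enone carbonyl 1,2 by axial hydride delivery from the α face, anti to the axial C6 methyl, giving the 11β-allylic alcohol, and cleaves the acetate reductively at −78 °C without opening the trisubstituted oxirane or exposing a β-hydroxy ketone to base.

Step 10
Reactants: 16 7β,11β-diol
Product: 17 7β,9β-diol
Conditions: Ph3SiOReO3 (5 mol%), Et2O, −50 → −20 °C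
Reagents that add atoms: none
Why: Rhenium-oxo-catalysed 1,3-transposition of the allylic alcohol proceeds through a [3,3]-sigmatropic shift of the perrhenate ester, which is necessarily suprafacial on the ring (11β-OH to 9β-OH), and the equilibrium favours the hydroxyl on C9, away from the quaternary C6.

Step 11
Reactants: 17 7β,9β-diol
Product: 18 bicyclic 3α,9β-diol
Conditions: BF3·OEt2 (0.3 equiv), CH2Cl2, −78 → −40 °C
Reagents that add atoms: none
Why: Lewis-acid-activated intramolecular epoxide opening by the C7 hydroxyl takes the 7-endo course at the tertiary, cation-stabilising C2 (Markovnikov control by the gem-dimethyl group), closing the oxepane trans-fused and leaving the C3–O bond, hence (3S), intact.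

Step 12
Reactants: 18 bicyclic 3α,9β-diol
Product: 19 11β-carboxamide
Conditions: Me2NCH(OMe)2 (6 equiv), xylene, 150 °C, sealed tube; aq. work-up
Reagents that add atoms: N,N-dimethylformamide dimethyl acetal, COC(OC)N(C)C
Why: Büchi [2,3]-sigmatropic rearrangement: exchange at the C9 hydroxyl and loss of methanol give an allyloxy(dimethylamino)carbene that bonds to C11 suprafacially from the β face of the C9–O bond, so the key C11–C12 bond and the C11 stereocentre are set by 1,3-chirality transfer while the alkene moves to C9=C10.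

Step 13
Reactants: 19 11β-carboxamide
Product: 20 bicyclic 3α,12-diol
Conditions: LiEt3BH (4 equiv), THF, 0 °C → rt
Reagents that add atoms: none
Why: LiEt3BH reduces the tertiary amide through the aldehyde (C–N cleavage) to the primary alcohol without epimerising C11.

Step 14
Reactants: 20 bicyclic 3α,12-diol
Product: 22 3α,10β,12-triol, via organomercurial 21 (not isolated)
Conditions: Hg(OAc)2 (1.2 equiv), THF/H2O (1:1), rt; then NaBH4, 3 M NaOH, 0 °C
Reagents that add atoms: water, O
Why: Oxymercuration–demercuration: the mercurinium ion forms on the open α face and water opens it trans-diaxially at the tertiary C10, where Markovnikov and Fürst–Plattner control coincide, giving the axial 10β-hydroxyl (methyl α) of half A.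

Step 15
Reactants: 22 3α,10β,12-triol
Product: 24 10β,12-oxetane, via primary tosylate 23 (not isolated)
Conditions: TsCl (1.05 equiv), Et3N, DMAP (cat.), CH2Cl2, 0 °C; then KOtBu, THF, 0 °C → rt
Reagents that add atoms: none
Why: Selective tosylation of the primary hydroxyl and intramolecular Williamson (4-exo-tet) displacement by the cis tertiary alkoxide give the cis-fused oxetane, which masks the C10 oxygen and turns C12 into an electrophile; no stereocentre changes.

Step 16
Reactants: 20 bicyclic 3α,12-diol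
Product: 25 primary iodide
Conditions: I2, PPh3, imidazole, CH2Cl2, 0 °C
Reagents that add atoms: iodine, II
Why: Appel-type iodination is selective for the primary hydroxyl over the hindered secondary C3 hydroxyl next to the gem-dimethyl carbon.

Step 17
Reactants: 25 primary iodide
Product: 26 silyl ether iodide
Conditions: tBuMe2SiOTf, 2,6-lutidine, CH2Cl2, −78 → 0 °C
Reagents that add atoms: tert-butyldimethylsilyl trifluoromethanesulfonate, CC(C)(C)[Si](C)(C)OS(=O)(=O)C(F)(F)F
Why: Silylation of the hindered secondary alcohol with the silyl triflate differentiates C3′–OH of half B from C3–OH of half A.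

Step 18
Reactants: 26 silyl ether iodide; 24 10β,12-oxetane
Product: 29 coupled diol, via primary alkyllithium 27 (not isolated), via oxetane lithium alkoxide 28 (not isolated)
Conditions: 26: tBuLi (2.1 equiv), Et2O/pentane, −78 °C; 24: MeLi (1.0 equiv), THF, −78 °C; combine, BF3·OEt2 (2.5 equiv), −78 °C
Reagents that add atoms: none
Why: Iodine–lithium exchange gives the primary alkyllithium, which opens the BF3-activated oxetane by SN2 attack at its only unsubstituted carbon C12, forming the C12–C12′ bond and releasing the 10β-hydroxyl; no stereocentre is touched.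

Step 19
Reactants: 29 coupled diol
Product: 30 9′α,10′α-epoxide
Conditions: 3-ClC6H4CO3H (1.2 equiv), CH2Cl2, 0 °C
Reagents that add atoms: 3-chloroperbenzoic acid, OOC(=O)c1cccc(Cl)c1
Why: Prilezhaev epoxidation of the only alkene occurs from the α face because the β face is shielded by the axial C6′ methyl and the C11′ side chain.

Step 20
Reactants: 30 9′α,10′α-epoxide
Product: 31 3α,10β,10′α-triol
Conditions: LiAlH4, THF, 65 °C
Reagents that add atoms: none
Why: LiAlH4 opens the oxirane by SN2 attack at the less hindered secondary C9′, leaving the oxygen on C10′ as the equatorial 10′α-hydroxyl with the methyl β, the C10-epimeric arrangement required in half B.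

Step 21
Reactants: 31 3α,10β,10′α-triol
Product: 33 triacetate silyl ether, via trilithium alkoxide 32 (not isolated)
Conditions: nBuLi (3.3 equiv), THF, −78 °C; then Ac2O (6 equiv), −78 → 0 °C
Reagents that add atoms: acetic anhydride, CC(=O)OC(C)=O
Why: O-Acylation of the preformed lithium alkoxides with acetic anhydride esterifies the secondary C3 hydroxyl and both hindered tertiary hydroxyls under non-ionising conditions, while the silyl ether keeps C3′ masked.

Step 22
Reactants: 33 triacetate silyl ether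
Product: 34 CNP0169816.1
Conditions: HF·pyridine, THF/pyridine, 0 °C → rt
Reagents that add atoms: none
Why: Fluoride-driven cleavage of the Si–O bond frees the C3′ hydroxyl and leaves the three acetates untouched.

## Compound list

1 | (S)-(+)-carvone, (5S)-2-methyl-5-(prop-1-en-2-yl)cyclohex-2-en-1-one | CC(=C)[C@H]1CC=C(C)C(=O)C1 | starting material
2 | (S)-α-hydroxy-γ-butyrolactone, (3S)-3-hydroxyoxolan-2-one | O[C@H]1CCOC1=O | starting material
3 | (3S)-2-methylpentane-2,3,5-triol | O[C@H](C(C)(C)O)CCO | intermediate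
4 | 2-[(4S)-2,2,5,5-tetramethyl-1,3-dioxolan-4-yl]ethan-1-ol | CC1(C)O[C@H](C(C)(C)O1)CCO | intermediate
5 | (4S)-4-(2-iodoethyl)-2,2,5,5-tetramethyl-1,3-dioxolane | CC1(C)O[C@H](C(C)(C)O1)CCI | intermediate
6 | cross-conjugated lithium dienolate of carvone (O–Li on C1, C1=C6 and C2=C3; not isolated) | CC(=C)[C@H]1CC=C(C)C(O[Li])=C1 | intermediate
7 | 6-methylcarvone, (5S)-2,6-dimethyl-5-(prop-1-en-2-yl)cyclohex-2-en-1-one, both C6 epimers | CC(=C)[C@H]1CC=C(C)C(=O)C1C | intermediate
8 | lithium dienolate of 6-methylcarvone (not isolated) | CC(=C)[C@H]1CC=C(C)C(O[Li])=C1C | intermediate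
9 | (5R,6R)-2,6-dimethyl-5-(prop-1-en-2-yl)-6-{2-[(4S)-2,2,5,5-tetramethyl-1,3-dioxolan-4-yl]ethyl}cyclohex-2-en-1-one (6-methyl cis, side chain trans to isopropenyl) | CC1(C)O[C@H](C(C)(C)O1)CC[C@]2(C)[C@H](CC=C(C)C2=O)C(C)=C | intermediate
10 | (5R,6R)-6-[(3S)-3,4-dihydroxy-4-methylpentyl]-2,6-dimethyl-5-(prop-1-en-2-yl)cyclohex-2-en-1-one | O[C@H](C(C)(C)O)CC[C@]1(C)[C@H](CC=C(C)C1=O)C(C)=C | intermediate
11 | cyclic orthoacetate (2-methoxy-2-methyl-1,3-dioxolane) of diol 10, orthoester carbon unassigned (not isolated) | COC1(C)O[C@H](C(C)(C)O1)CC[C@]2(C)[C@H](CC=C(C)C2=O)C(C)=C | intermediate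
12 | (3S)-3-acetoxy-4-chloro-4-methylpentyl analogue of 10 (secondary acetate, tertiary chloride; not isolated) | CC(=O)O[C@H](C(C)(C)Cl)CC[C@]1(C)[C@H](CC=C(C)C1=O)C(C)=C | intermediate
13 | (5R,6R)-6-{2-[(2S)-3,3-dimethyloxiran-2-yl]ethyl}-2,6-dimethyl-5-(prop-1-en-2-yl)cyclohex-2-en-1-one | CC1(C)O[C@H]1CC[C@]2(C)[C@H](CC=C(C)C2=O)C(C)=C | intermediate
14 | α-methoxy hydroperoxide of 13, isopropenyl replaced by C(CH3)(OCH3)OOH on C7 (not isolated) | CC1(C)O[C@H]1CC[C@]2(C)[C@H](CC=C(C)C2=O)C(C)(OC)OO | intermediate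
15 | 7β-acetoxy-6β,10-dimethyl-6α-{2-[(2S)-3,3-dimethyloxiran-2-yl]ethyl}cyclohex-9-en-11-one (target locants; acetoxy cis to the C6 methyl) | CC1(C)O[C@H]1CC[C@]2(C)[C@H](CC=C(C)C2=O)OC(C)=O | intermediate
16 | 6β,10-dimethyl-6α-{2-[(2S)-3,3-dimethyloxiran-2-yl]ethyl}cyclohex-9-ene-7β,11β-diol (target locants) | CC1(C)O[C@H]1CC[C@]2(C)[C@H](CC=C(C)[C@H]2O)O | intermediate
17 | 6β,10-dimethyl-6α-{2-[(2S)-3,3-dimethyloxiran-2-yl]ethyl}cyclohex-10-ene-7β,9β-diol (target locants) | CC1(C)O[C@H]1CC[C@]2(C)[C@H](C[C@@H](O)C(C)=C2)O | intermediate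
18 | trans-fused oxepane–cyclohexene, 2,2,6β,10-tetramethyl, C10=C11, 3α,9β-diol, (3S) | O[C@H]1CC[C@]2(C)[C@H](C[C@@H](O)C(C)=C2)OC1(C)C | intermediate
19 | trans-fused bicycle, C9=C10, 3α-hydroxy, 11β-(N,N-dimethylcarboxamide) | O[C@H]1CC[C@]2(C)[C@H](CC=C(C)[C@H]2C(=O)N(C)C)OC1(C)C | intermediate
20 | trans-fused bicycle, C9=C10, 3α-hydroxy, 11β-hydroxymethyl (3α,12-diol) | O[C@H]1CC[C@]2(C)[C@H](CC=C(C)[C@H]2CO)OC1(C)C | intermediate
21 | 9α-(acetoxymercurio)-10β-hydroxy adduct of 20 (not isolated) | O[C@H]1CC[C@]2(C)[C@H](C[C@H]([Hg]OC(C)=O)[C@@](C)(O)[C@H]2CO)OC1(C)C | intermediate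
22 | saturated bicycle, 3α,10β,12-triol, 10α-methyl (axial tertiary 10β-OH cis to the 11β-CH2OH) | O[C@H]1CC[C@]2(C)[C@H](CC[C@@](C)(O)[C@H]2CO)OC1(C)C | intermediate
23 | 12-O-tosylate of 22 (not isolated) | O[C@H]1CC[C@]2(C)[C@H](CC[C@@](C)(O)[C@H]2COS(=O)(=O)c3ccc(C)cc3)OC1(C)C | intermediate
24 | cis-fused oxetane, O bridging C10 (β) and C12, 3α-hydroxy | O[C@H]1CC[C@]2(C)[C@H](CC[C@@]3(C)OC[C@@H]23)OC1(C)C | intermediate
25 | trans-fused bicycle, C9=C10, 3α-hydroxy, 11β-iodomethyl | O[C@H]1CC[C@]2(C)[C@H](CC=C(C)[C@H]2CI)OC1(C)C | intermediate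
26 | 3-O-tert-butyldimethylsilyl ether of 25 | CC(C)(C)[Si](C)(C)O[C@H]1CC[C@]2(C)[C@H](CC=C(C)[C@H]2CI)OC1(C)C | intermediate
27 | primary alkyllithium from 26, Li on C12′ (not isolated) | CC(C)(C)[Si](C)(C)O[C@H]1CC[C@]2(C)[C@H](CC=C(C)[C@H]2C[Li])OC1(C)C | intermediate
28 | lithium 3-alkoxide of oxetane 24 (not isolated) | [Li]O[C@H]1CC[C@]2(C)[C@H](CC[C@@]3(C)OC[C@@H]23)OC1(C)C | intermediate
29 | coupled dimer: half A saturated with 3α-OH and 10β-OH, CH2–CH2 bridge C12–C12′, half B with C9′=C10′ and 3′α-OSiMe2tBu | O[C@H]1CC[C@]2(C)[C@H](CC[C@@](C)(O)[C@H]2CC[C@H]2[C@]3(C)CC[C@H](O[Si](C)(C)C(C)(C)C)C(C)(C)O[C@H]3CC=C2C)OC1(C)C | intermediate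
30 | 9′α,10′α-epoxide of 29 | O[C@H]1CC[C@]2(C)[C@H](CC[C@@](C)(O)[C@H]2CC[C@H]2[C@]3(C)CC[C@H](O[Si](C)(C)C(C)(C)C)C(C)(C)O[C@H]3C[C@@H]4O[C@]24C)OC1(C)C | intermediate
31 | dimer 3α,10β,10′α-triol 3′-silyl ether (half A: axial 10β-OH; half B: equatorial 10′α-OH, 10′β-methyl) | O[C@H]1CC[C@]2(C)[C@H](CC[C@@](C)(O)[C@H]2CC[C@H]2[C@]3(C)CC[C@H](O[Si](C)(C)C(C)(C)C)C(C)(C)O[C@H]3CC[C@]2(C)O)OC1(C)C | intermediate
32 | trilithium alkoxide of 31 (not isolated) | [Li]O[C@H]1CC[C@]2(C)[C@H](CC[C@@](C)(O[Li])[C@H]2CC[C@H]2[C@]3(C)CC[C@H](O[Si](C)(C)C(C)(C)C)C(C)(C)O[C@H]3CC[C@]2(C)O[Li])OC1(C)C | intermediate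
33 | 3,10,10′-triacetate 3′-O-tert-butyldimethylsilyl ether | CC(=O)O[C@H]1CC[C@]2(C)[C@H](CC[C@@](C)(OC(C)=O)[C@H]2CC[C@H]2[C@]3(C)CC[C@H](O[Si](C)(C)C(C)(C)C)C(C)(C)O[C@H]3CC[C@]2(C)OC(C)=O)OC1(C)C | intermediate
34 | CNP0169816.1, (3S,6S,7S,10R,11S)-half A 3,10-diacetate linked by C12–C12′ to (3′S,6′S,7′S,10′S,11′S)-half B 10′-acetate 3′-ol | CC(=O)O[C@H]1CC[C@]2(C)[C@H](CC[C@@](C)(OC(C)=O)[C@H]2CC[C@H]2[C@]3(C)CC[C@H](O)C(C)(C)O[C@H]3CC[C@]2(C)OC(C)=O)OC1(C)C | target

## Step count and risks

Total step count: 22. Longest linear sequence: 19 steps (from 2: steps 1–3, 5–13, 14–15 or 16–17, 18–22).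

Steps most likely to fail:

Step 10 (position of the allylic-alcohol equilibrium and fidelity of the suprafacial shift in the presence of the oxirane). The fallback sets out from 15 and returns at 17. Luche reduction (NaBH4, CeCl3·7H2O, MeOH, −78 °C) gives the 11β-allylic alcohol 7-acetate F1. Hydroxyl-directed epoxidation (VO(acac)2 cat., tBuOOH, CH2Cl2) gives the syn 9β,10β-epoxy alcohol F2. 1,1′-Thiocarbonyldiimidazole with DMAP gives the O-thiocarbonylimidazolide F3. Bu3SnH/AIBN in toluene at 80 °C generates the C11 radical, which opens the adjacent oxirane and, after hydrogen transfer, delivers the transposed 9β-alcohol 7-acetate F4. K2CO3 in MeOH at 0 °C removes the acetate to give 17.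

Step 11 (6-exo attack at C3 may compete with the wanted 7-endo attack at C2). The fallback sets out from 17 and returns at 18. Al(OiPr)3 in toluene at 110 °C isomerises the oxirane to the secondary allylic alcohol with an isopropenyl terminus F5, with the C3–O bond untouched. Intramolecular Markovnikov alkoxymercuration of that 1,1-disubstituted alkene by the C7 hydroxyl (Hg(OCOCF3)2, CH2Cl2, 0 °C), where only the tertiary C2 can be attacked, gives the oxepanyl-methylmercury trifluoroacetate F6. NaBH4/NaOH reduces C–Hg to the second C2 methyl and gives 18.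

Step 18 (SN2 opening of a hindered oxetane by a β-branched alkyllithium). The fallback sets out from 26 and 22 and returns at 29 by Julia–Kocienski olefination and alkene reduction. Iodide 26 with 1-phenyl-1H-tetrazole-5-thiol and K2CO3 in DMF gives the tetrazolyl sulfide F7, which (NH4)6Mo7O24/H2O2 in EtOH oxidises to the tetrazolyl sulfone F8. Triol 22 is oxidised at the primary hydroxyl only (TEMPO cat., PhI(OAc)2, CH2Cl2) to the 3α,10β-dihydroxy 12-aldehyde F9 and silylated (Me3SiCl, imidazole) to the bis-trimethylsilyl ether aldehyde F10. KN(SiMe3)2 in THF at −78 °C with F8, then F10, gives the C12=C12′ alkene F11. Diimide (TsNHNH2, NaOAc, 85 °C) reduces only this disubstituted alkene to the saturated bis-trimethylsilyl ether F12, and K2CO3/MeOH removes the two trimethylsilyl groups to give 29.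

## Further compounds

F1 | step 10 | 11β-hydroxy-7β-acetoxy cyclohex-9-ene with the epoxy side chain (Luche product of 15) | CC1(C)O[C@H]1CC[C@]2(C)[C@H](CC=C(C)[C@H]2O)OC(C)=O
F2 | step 10 | 9β,10β-epoxy-11β-hydroxy-7β-acetate | CC1(C)O[C@H]1CC[C@]2(C)[C@H](C[C@H]3O[C@@]3(C)[C@H]2O)OC(C)=O
F3 | step 10 | 11-O-(imidazol-1-ylthiocarbonyl) derivative of F2 | CC1(C)O[C@H]1CC[C@]2(C)[C@H](C[C@H]3O[C@@]3(C)[C@H]2OC(=S)n2ccnc2)OC(C)=O
F4 | step 10 | 9β-hydroxy-7β-acetoxy cyclohex-10-ene with the epoxy side chain | CC1(C)O[C@H]1CC[C@]2(C)[C@H](C[C@@H](O)C(C)=C2)OC(C)=O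
F5 | step 11 | 7β,9β-diol of 17 with side chain (3S)-3-hydroxy-4-methylpent-4-enyl | CC(=C)[C@@H](O)CC[C@]1(C)[C@H](C[C@@H](O)C(C)=C1)O
F6 | step 11 | bicyclic 3α,9β-diol with C2 bearing methyl and CH2HgOCOCF3, C2 unassigned | O[C@H]1CC[C@]2(C)[C@H](C[C@@H](O)C(C)=C2)OC1(C)C[Hg]OC(=O)C(F)(F)F
F7 | step 18 | 1-phenyl-1H-tetrazol-5-yl sulfide from 26 | CC(C)(C)[Si](C)(C)O[C@H]1CC[C@]2(C)[C@H](CC=C(C)[C@H]2CSc2nnnn2-c2ccccc2)OC1(C)C
F8 | step 18 | 1-phenyl-1H-tetrazol-5-yl sulfone | CC(C)(C)[Si](C)(C)O[C@H]1CC[C@]2(C)[C@H](CC=C(C)[C@H]2CS(=O)(=O)c2nnnn2-c2ccccc2)OC1(C)C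
F9 | step 18 | 3α,10β-dihydroxy 11β-carbaldehyde from 22 | O[C@H]1CC[C@]2(C)[C@H](CC[C@@](C)(O)[C@H]2C=O)OC1(C)C
F10 | step 18 | 3,10-bis(trimethylsilyl) ether of F9 | C[Si](C)(C)O[C@H]1CC[C@]2(C)[C@H](CC[C@@](C)(O[Si](C)(C)C)[C@H]2C=O)OC1(C)C
F11 | step 18 | C12=C12′ alkene, E/Z mixture, bis-trimethylsilyl ether | C[Si](C)(C)O[C@H]1CC[C@]2(C)[C@H](CC[C@@](C)(O[Si](C)(C)C)[C@H]2C=C[C@H]2[C@]3(C)CC[C@H](O[Si](C)(C)C(C)(C)C)C(C)(C)O[C@H]3CC=C2C)OC1(C)C
F12 | step 18 | 3,10-bis(trimethylsilyl) ether of 29 | C[Si](C)(C)O[C@H]1CC[C@]2(C)[C@H](CC[C@@](C)(O[Si](C)(C)C)[C@H]2CC[C@H]2[C@]3(C)CC[C@H](O[Si](C)(C)C(C)(C)C)C(C)(C)O[C@H]3CC=C2C)OC1(C)C
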